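**Retrosynthetic overview**
1. The strategy rests on C6 of ring A: a fully substituted alkene carbon wedged between the gem-dimethyl quaternary C1 and the methyl-bearing C5, which carries the C7≡C8 alkyne. The C6–C7 bond is the most crowded bond of the skeleton, so it is made last, by Sonogashira coupling of a ring A enol triflate with the complete C31 terminal polyenyne (chain plus ring B), followed only by desilylation.
2. The ring A triflate comes from (4R,6R)-actinol, which already holds the C3 carbinol: silylation, then enolate triflation (the ketone can enolize on one side only).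
3. The C31 polyenyne comes from an E-selective Wittig reaction at C11=C12 between a ring B C25 aldehyde and a C6 enyne tributylphosphonium salt made from (E)-3-methylpent-2-en-4-yn-1-ol.
4. The C25 aldehyde comes from a Wittig reaction at C11'=C12' between the C10 dialdehyde and a C15 phosphonium salt. That salt is made from (R)-α-ionone (vinyl Grignard, then PPh3·HBr), and (R)-α-ionone is obtained by classical resolution of the racemate.
5. No ring is formed in the route: ring A is taken from actinol and ring B from α-ionone.

Key step: step 11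

Remark: atoms are numbered as in carotenoids (ring A and its half of the chain C1–C15, ring B and its half C1'–C15'). All polyene intermediates are assumed to be handled under argon in dim light.

**Step 1**
Reactants: 1 (4R,6R)-4-hydroxy-2,2,6-trimethylcyclohexanone (actinol)
Product: 2 (4R,6R)-4-(tert-butyldimethylsilyloxy)-2,2,6-trimethylcyclohexanone
Conditions: TBSCl, imidazole, DMF, rt
Reagents that add atoms: tert-butyldimethylsilyl chloride (TBSCl), CC(C)(C)[Si](C)(C)Cl
Why: Imidazole-promoted silylation of the unhindered secondary alcohol (silyl ether protection) masks the C3 carbinol without touching the carbinol stereocentre.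

**Step 2**
Reactants: 2 silyl ether of actinol
Product: 4 (4R)-4-(tert-butyldimethylsilyloxy)-2,6,6-trimethylcyclohex-1-en-1-yl trifluoromethanesulfonate, via lithium enolate 3 (not isolated)
Conditions: LiN(i-Pr)2, THF, −78 → 0 °C; then PhNTf2, −78 °C → rt
Reagents that add atoms: N-phenylbis(trifluoromethanesulfonimide) (PhNTf2), O=S(=O)(N(c1ccccc1)S(=O)(=O)C(F)(F)F)C(F)(F)F; lithium diisopropylamide, [Li]N(C(C)C)C(C)C (supplies the lithium of intermediate 3 only)
Why: Enolate O-triflation: the ketone has α-hydrogen only on the methyl-bearing carbon, so a single tetrasubstituted enolate and a single enol triflate can form, and the silyloxy group is γ to the carbonyl and cannot be eliminated.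

**Step 3**
Reactants: 5 (1R,2S,5R)-(−)-menthyl chloroformate
Product: 6 (1R,2S,5R)-(−)-menthyl carbazate (menthyl hydrazinecarboxylate)
Conditions: N2H4·H2O (excess), Et2O, 0 °C → rt
Reagents that add atoms: hydrazine hydrate, NN.O
Why: Acyl substitution of the chloroformate by hydrazine (carbazate formation) is fast, and the excess of hydrazine suppresses double acylation.

**Step 4**
Reactants: 7 racemic α-ionone; 6 (−)-menthyl carbazate
Product: 8 (−)-menthyl carbazate hydrazone of (R)-α-ionone (C=N E, ring carbon 1R)
Conditions: EtOH, AcOH (cat.), NaOAc, reflux; fractional crystallization (EtOH/H2O)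
Reagents that add atoms: none
Why: Hydrazone condensation gives two diastereomers that differ only at ring B C6', and classical resolution by fractional crystallization (the (R)-ketone diastereomer is taken from crystals or mother liquor as its solubility dictates) selects the C6' configuration of the target.

**Step 5**
Reactants: 8 resolved hydrazone
Product: 9 (R)-α-ionone
Conditions: 1 M aq. H2SO4, steam distillation
Reagents that add atoms: water, O
Why: Acid-catalysed hydrolysis of the N-acylhydrazone, with the volatile ketone removed as it forms, should return the enone under conditions too mild to move the ring double bond or to epimerize C6'.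

**Step 6**
Reactants: 9 (R)-α-ionone
Product: 10 (1E)-3-methyl-1-[(1R)-2,6,6-trimethylcyclohex-2-en-1-yl]penta-1,4-dien-3-ol (vinyl-α-ionol, epimer mixture at the carbinol carbon)
Conditions: CH2=CHMgBr, THF, −20 → 0 °C; aq. NH4Cl
Reagents that add atoms: vinylmagnesium bromide, C=C[Mg]Br
Why: Grignard 1,2-addition to the methyl ketone; the new carbinol centre forms without control, which does not matter because it is ionized in step 7, and C6' is not touched.

**Step 7**
Reactants: 10 vinyl-α-ionol
Product: 11 [(2E,4E)-3-methyl-5-[(1R)-2,6,6-trimethylcyclohex-2-en-1-yl]penta-2,4-dien-1-yl]triphenylphosphonium bromide (C15 salt, mainly 9'E)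
Conditions: PPh3·HBr, MeOH, rt
Reagents that add atoms: triphenylphosphine hydrobromide, [Br-].[PH+](c1ccccc1)(c1ccccc1)c1ccccc1
Why: Acid-promoted ionization of the tertiary bis-allylic alcohol to a pentadienyl cation and capture by PPh3 at the unhindered primary terminus (phosphonium salt formation with allylic transposition) should give the conjugated dienyl salt without involving C6'.

**Step 8**
Reactants: 11 C15 phosphonium bromide; 12 (2E,4E,6E)-2,7-dimethylocta-2,4,6-trienedial (C10 dialdehyde)
Product: 15 all-E C25 aldehyde (2E,4E,6E,8E,10E,12E)-2,7,11-trimethyl-13-[(1R)-2,6,6-trimethylcyclohex-2-en-1-yl]trideca-2,4,6,8,10,12-hexaenal, via C15 ylide 13 (not isolated), via crude C25 aldehyde Z/E mixture 14 (not isolated)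
Conditions: NaOMe, MeOH/CH2Cl2, 0 °C → rt (11 added slowly to 3 equiv of 12); then I2 (cat.), CH2Cl2/hexane, rt, daylight; chromatography, crystallization
Reagents that add atoms: none
Why: Wittig olefination with the semi-stabilized allylic ylide forms C11'=C12', the excess of dialdehyde favours mono-condensation, and iodine-catalysed equilibration of this ordinary polyenal should funnel the Z isomers at C9' and C11' into the thermodynamically preferred all-E aldehyde.

**Step 9**
Reactants: 16 (E)-3-methylpent-2-en-4-yn-1-ol
Product: 18 tributyl[(2E)-3-methylpent-2-en-4-yn-1-yl]phosphonium bromide, via (E)-5-bromo-3-methylpent-3-en-1-yne 17 (not isolated)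
Conditions: PBr3, Et2O, −10 → 0 °C; then PBu3, toluene, 0 °C → rt
Reagents that add atoms: phosphorus tribromide, BrP(Br)Br; tributylphosphine, CCCCP(CCCC)CCCC
Why: SN2 bromination of the primary allylic alcohol and SN2 quaternization of PBu3 (phosphonium salt formation) both leave the C9=C10 geometry and the terminal alkyne untouched.

**Step 10**
Reactants: 18 C6 tributylphosphonium bromide; 15 all-E C25 aldehyde
Product: 20 C31 polyenyne (3E,5E,7E,9E,11E,13E,15E,17E)-3,7,12,16-tetramethyl-18-[(1R)-2,6,6-trimethylcyclohex-2-en-1-yl]octadeca-3,5,7,9,11,13,15,17-octaen-1-yne, via C6 ylide 19 (not isolated)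
Conditions: KOt-Bu (slightly less than 1 equiv per 18), THF, −78 °C; then 15, −78 → 0 °C, Ar, dark
Reagents that add atoms: none
Why: Wittig olefination with an allylic trialkylphosphonium ylide, a reagent class that is E-selective because oxaphosphetane formation is reversible, should form C11=C12 as the E isomer, and the phosphonium α-CH is far more acidic than the alkyne CH, so the base gives the ylide only.

**Step 11**
Reactants: 4 ring A enol triflate; 20 C31 polyenyne
Product: 21 tert-butyldimethylsilyl ether of the target
Conditions: Pd(PPh3)4 (5–10 mol %), CuI (10–20 mol %), i-Pr2NH, DMF, rt → 40 °C, Ar, dark (1.3 equiv of 4)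
Reagents that add atoms: none
Why: Sonogashira coupling: zerovalent palladium inserts into the C6–OTf bond of 4 to give a cyclohexenyl divalent palladium triflate, the monovalent copper acetylide formed from the C7–H terminus of 20 with CuI and i-Pr2NH transmetalates, and reductive elimination forms the C6–C7 bond and returns zerovalent palladium. The closest known reaction type is the coupling of 2,6,6-trimethylcyclohexenyl triflates with terminal enynes, here run with a longer polyenyne partner. No ring is closed and no stereocentre is created; C3 and C6' are spectators and keep their configuration. The step needs site selectivity, which is fixed because 4 has a single triflate and 20 a single terminal alkyne, and it needs a nucleophile slim enough to reach C6 between the quaternary C1 and the methyl-bearing C5, which the rod-shaped acetylide provides. It also needs retention of the eight E double bonds, in particular C9=C10, which the amine base, low temperature and darkness should secure, and suppression of oxidative alkyne dimerization, which exclusion of oxygen and the slight excess of 4 should secure.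

**Step 12**
Reactants: 21 silyl ether of the target
Product: 22 (3R,6'R)-7,8-didehydro-β,ε-caroten-3-ol (all-E), the target
Conditions: Bu4NF, AcOH, THF, 0 °C → rt; crystallization
Reagents that add atoms: none
Why: Fluoride-induced desilylation under acetic acid buffering frees the C3 carbinol without disturbing the polyenyne geometry or either stereocentre, and crystallization should remove minor Z isomers.

**Compound list**
1 | (4R,6R)-4-hydroxy-2,2,6-trimethylcyclohexanone (actinol) | O=C1C(C)(C)C[C@H](O)C[C@H]1C | starting material
2 | (4R,6R)-4-(tert-butyldimethylsilyloxy)-2,2,6-trimethylcyclohexanone | O=C1C(C)(C)C[C@H](O[Si](C)(C)C(C)(C)C)C[C@H]1C | intermediate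
3 | lithium enolate of 2 (lithium (4R)-4-(tert-butyldimethylsilyloxy)-2,6,6-trimethylcyclohex-1-en-1-olate) | [Li]OC1=C(C)C[C@@H](O[Si](C)(C)C(C)(C)C)CC1(C)C | intermediate
4 | (4R)-4-(tert-butyldimethylsilyloxy)-2,6,6-trimethylcyclohex-1-en-1-yl trifluoromethanesulfonate | FC(F)(F)S(=O)(=O)OC1=C(C)C[C@@H](O[Si](C)(C)C(C)(C)C)CC1(C)C | intermediate
5 | (1R,2S,5R)-(−)-menthyl chloroformate | ClC(=O)O[C@@H]1C[C@H](C)CC[C@H]1C(C)C | starting material
6 | (1R,2S,5R)-(−)-menthyl carbazate | NNC(=O)O[C@@H]1C[C@H](C)CC[C@H]1C(C)C | intermediate
7 | racemic α-ionone | CC1=CCCC(C)(C)C1/C=C/C(C)=O | starting material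
8 | (−)-menthyl carbazate hydrazone of (R)-α-ionone (C=N E) | C/C(=N\NC(=O)O[C@@H]1C[C@H](C)CC[C@H]1C(C)C)/C=C/[C@H]1C(C)=CCCC1(C)C | intermediate
9 | (R)-α-ionone | CC1=CCCC(C)(C)[C@H]1/C=C/C(C)=O | intermediate
10 | (1E)-3-methyl-1-[(1R)-2,6,6-trimethylcyclohex-2-en-1-yl]penta-1,4-dien-3-ol (carbinol epimers) | CC1=CCCC(C)(C)[C@H]1/C=C/C(C)(O)C=C | intermediate
11 | [(2E,4E)-3-methyl-5-[(1R)-2,6,6-trimethylcyclohex-2-en-1-yl]penta-2,4-dien-1-yl]triphenylphosphonium bromide | CC1=CCCC(C)(C)[C@H]1/C=C/C(C)=C/C[P+](c1ccccc1)(c1ccccc1)c1ccccc1.[Br-] | intermediate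
12 | (2E,4E,6E)-2,7-dimethylocta-2,4,6-trienedial | O=C/C(C)=C/C=C/C=C(C)/C=O | starting material
13 | C15 ylide from 11 | CC1=CCCC(C)(C)[C@H]1/C=C/C(C)=C/C=P(c1ccccc1)(c1ccccc1)c1ccccc1 | intermediate
14 | crude C25 aldehyde, Z/E mixture at C9'=C10' and C11'=C12' | CC1=CCCC(C)(C)[C@H]1/C=C/C(C)=CC=C/C(C)=C/C=C/C=C(C)/C=O | intermediate
15 | (2E,4E,6E,8E,10E,12E)-2,7,11-trimethyl-13-[(1R)-2,6,6-trimethylcyclohex-2-en-1-yl]trideca-2,4,6,8,10,12-hexaenal (all-E C25 aldehyde, CHO = C12) | CC1=CCCC(C)(C)[C@H]1/C=C/C(C)=C/C=C/C(C)=C/C=C/C=C(C)/C=O | intermediate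
16 | (E)-3-methylpent-2-en-4-yn-1-ol | C#C/C(C)=C/CO | starting material
17 | (E)-5-bromo-3-methylpent-3-en-1-yne | C#C/C(C)=C/CBr | intermediate
18 | tributyl[(2E)-3-methylpent-2-en-4-yn-1-yl]phosphonium bromide | C#C/C(C)=C/C[P+](CCCC)(CCCC)CCCC.[Br-] | intermediate
19 | C6 ylide from 18 | C#C/C(C)=C/C=P(CCCC)(CCCC)CCCC | intermediate
20 | (3E,5E,7E,9E,11E,13E,15E,17E)-3,7,12,16-tetramethyl-18-[(1R)-2,6,6-trimethylcyclohex-2-en-1-yl]octadeca-3,5,7,9,11,13,15,17-octaen-1-yne (C31 polyenyne) | CC1=CCCC(C)(C)[C@H]1/C=C/C(C)=C/C=C/C(C)=C/C=C/C=C(C)/C=C/C=C(\C)C#C | intermediate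
21 | tert-butyldimethylsilyl ether of (3R,6'R)-7,8-didehydro-β,ε-caroten-3-ol | CC1=CCCC(C)(C)[C@H]1/C=C/C(C)=C/C=C/C(C)=C/C=C/C=C(C)/C=C/C=C(\C)C#CC1=C(C)C[C@@H](O[Si](C)(C)C(C)(C)C)CC1(C)C | intermediate
22 | (3R,6'R)-7,8-didehydro-β,ε-caroten-3-ol (all-E) | CC1=CCCC(C)(C)[C@H]1/C=C/C(C)=C/C=C/C(C)=C/C=C/C=C(C)/C=C/C=C(\C)C#CC1=C(C)C[C@@H](O)CC1(C)C | target

**Step count**
Total: 12 steps. Longest linear sequence: 9 steps (3, 4, 5, 6, 7, 8, 10, 11, 12), or 8 counted from α-ionone.

**Steps most likely to fail**

Step 11 (key coupling). Oxidative addition at the crowded C6–OTf bond may be slow enough that oxidative dimerization of the copper acetylide, metal-mediated E/Z scrambling or decomposition of the long polyenyne outruns the cross-coupling. The fallback sets out from 4 and 16 and comes back at 21. It keeps the same C6–C7 bond and the same reaction but puts it on a small, robust partner. Triflate 4 is coupled under Pd(PPh3)4/CuI/i-Pr2NH with an excess of enynol 16 to give the ring A enynol (2E)-5-[(4R)-4-(tert-butyldimethylsilyloxy)-2,6,6-trimethylcyclohex-1-en-1-yl]-3-methylpent-2-en-4-yn-1-ol F1. Appel bromination (CBr4, PPh3, CH2Cl2, 0 °C) gives the allylic bromide F2, and PBu3 gives the ring A C15 tributylphosphonium bromide F3. The ylide of F3 (KOt-Bu, THF, −78 °C) is then condensed with C25 aldehyde 15, forming C11=C12 and delivering 21 directly; step 10 is no longer needed.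

Step 10 (geometry of the polyenyne). E selectivity at the new C11=C12 bond may be incomplete, and rotation about C9=C10 in the delocalized ylide may erode the 9E geometry. Equilibration cannot repair this, because in 7,8-didehydro polyenes the 9Z isomer is not expected to be disfavoured. The fallback sets out from 15 and comes back at 20. It builds the chain as an ordinary polyenal, where all-E is the thermodynamic isomer, and makes the alkyne last. Aldehyde 15 is extended by two carbons with the ylide of (1,3-dioxolan-2-ylmethyl)triphenylphosphonium bromide (KOt-Bu, THF) to the C27 dioxolane F4, which is hydrolysed with aqueous oxalic acid to the C27 aldehyde F5. Wittig reaction with the stabilized ylide 2-(triphenylphosphoranylidene)propanal gives the C30 aldehyde F6, which can be equilibrated with catalytic I2 and crystallized as the all-E isomer. Colvin one-carbon homologation with Me3SiC(Li)N2 (THF, −78 → 0 °C) then turns the formyl group into the terminal alkyne of 20 without touching any double bond.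

Step 8 (mono-olefination of the dialdehyde). Statistical double condensation on the symmetrical dialdehyde may consume the resolved C15 salt and complicate purification. The fallback sets out from 12 and 18 and comes back at 20, reversing the order of the two olefinations. An excess of 12 is first condensed with the cheap ylide 19 (from 18) to the C16 aldehyde (2E,4E,6E,8E,10E)-2,7,11-trimethyltrideca-2,4,6,8,10-pentaen-12-ynal F7, purified by crystallization while the molecule is still small. The resolved salt 11 is then spent, through ylide 13, on a mono-aldehyde, forming C11'=C12' and giving 20. The minor hindered 11'Z isomer of this last olefination is removed by crystallization, without iodine.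

**Further compounds**
F1 | step 11 | (2E)-5-[(4R)-4-(tert-butyldimethylsilyloxy)-2,6,6-trimethylcyclohex-1-en-1-yl]-3-methylpent-2-en-4-yn-1-ol | OC/C=C(\C)C#CC1=C(C)C[C@@H](O[Si](C)(C)C(C)(C)C)CC1(C)C
F2 | step 11 | (4R)-1-[(3E)-5-bromo-3-methylpent-3-en-1-yn-1-yl]-4-(tert-butyldimethylsilyloxy)-2,6,6-trimethylcyclohex-1-ene | BrC/C=C(\C)C#CC1=C(C)C[C@@H](O[Si](C)(C)C(C)(C)C)CC1(C)C
F3 | step 11 | tributyl[(2E)-5-[(4R)-4-(tert-butyldimethylsilyloxy)-2,6,6-trimethylcyclohex-1-en-1-yl]-3-methylpent-2-en-4-yn-1-yl]phosphonium bromide | CCCC[P+](CCCC)(CCCC)C/C=C(\C)C#CC1=C(C)C[C@@H](O[Si](C)(C)C(C)(C)C)CC1(C)C.[Br-]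
F4 | step 10 | ethylene acetal of the C27 aldehyde F5 (new C11=C12 bond as Z/E mixture) | CC1=CCCC(C)(C)[C@H]1/C=C/C(C)=C/C=C/C(C)=C/C=C/C=C(C)/C=CC1OCCO1
F5 | step 10 | (2E,4E,6E,8E,10E,12E,14E)-4,9,13-trimethyl-15-[(1R)-2,6,6-trimethylcyclohex-2-en-1-yl]pentadeca-2,4,6,8,10,12,14-heptaenal | CC1=CCCC(C)(C)[C@H]1/C=C/C(C)=C/C=C/C(C)=C/C=C/C=C(C)/C=C/C=O
F6 | step 10 | (2E,4E,6E,8E,10E,12E,14E,16E)-2,6,11,15-tetramethyl-17-[(1R)-2,6,6-trimethylcyclohex-2-en-1-yl]heptadeca-2,4,6,8,10,12,14,16-octaenal | CC1=CCCC(C)(C)[C@H]1/C=C/C(C)=C/C=C/C(C)=C/C=C/C=C(C)/C=C/C=C(\C)C=O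
F7 | step 8 | (2E,4E,6E,8E,10E)-2,7,11-trimethyltrideca-2,4,6,8,10-pentaen-12-ynal | O=C/C(C)=C/C=C/C=C(C)/C=C/C=C(\C)C#C
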